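**Retrosynthetic overview**

1. Locants: C1–C14 are the ring carbons (C1 = CH carrying C15, C3 = CHOAc, C4 = methyl-bearing carbon on the ring oxygen, C7 = CHOH, C8 = methylene-bearing carbon, C11=C12 = trisubstituted alkene), C15 = OCMe2; the target is (1R,3R,4S,7R). The strategy rests on one feature: C2–C9 with the C4 methyl and the C8 methylene is the carbon chain of linalool, and its tertiary vinyl carbinol C4 can hand its chirality to C1.
2. The tetrahydropyran (C1–C2–C3–C4–O–C15) is closed last, by 6-endo opening of the (3R,4R)-epoxide by the C15 carbinol (C4–O bond, inversion); the epoxide comes from C15-hydroxyl-directed epoxidation of (E)-C3=C4, the carbinol from the C15 acid.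
3. Key disconnection: C1–C2, by Ireland–Claisen ring transposition of the 14-membered lactone (C15 ester on the C4 oxygen) into the 14-membered carbocycle with (E)-C3=C4 and (1R).
4. The lactone comes from C9–C10 ring closure (C10 sulfonyl carbanion on the C9 allylic chloride) of the open-chain C4 ester, then desulfonylation.
5. Fragments: C2–C9 from (S)-linalool (asymmetric epoxidation sets C7, epoxide-to-allylic-alcohol isomerization, ene chlorination); the C10–C15 acid from 5-hexyn-1-ol (Negishi carboalumination). Ring order: 14-membered lactone, 14-membered carbocycle, tetrahydropyran.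

Key step: step 14

Assumption: (S)-(+)-linalool of high enantiomeric purity and the D-fructose-derived ketone catalyst are bought. C10 of sulfone 18 forms as an epimer mixture, which does not matter because that centre is removed in step 13.

**Route**

Step 1
Reactants: 1 (S)-(+)-linalool
Product: 2 (3S)-3,7-dimethyl-3-(trimethylsilyloxy)octa-1,6-diene
Conditions: TMSCl, imidazole, DMF, rt
Reagents that add atoms: chlorotrimethylsilane, C[Si](C)(C)Cl
Why: Silylation of the tertiary alcohol masks the C4 oxygen, so that it can neither open the C7–C8 epoxide made next nor take part in the electrophilic chlorination of step 5.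

Step 2
Reactants: 2 (3S)-3,7-dimethyl-3-(trimethylsilyloxy)octa-1,6-diene
Product: 3 (3S,6R)-6,7-epoxy-3,7-dimethyl-3-(trimethylsilyloxy)oct-1-ene
Conditions: D-fructose-derived ketone catalyst (0.3 equiv), KHSO5 (as Oxone), K2CO3, Bu4NHSO4, MeCN–CH2(OMe)2/aq. Na2B4O7 buffer, 0 °C
Reagents that add atoms: potassium peroxymonosulfate, [K+].[O-]S(=O)(=O)OO
Why: Shi asymmetric epoxidation, in which the chiral dioxirane attacks only the electron-rich trisubstituted alkene through a spiro transition state and should set C7 as R under reagent control, the vinyl group being inert and C4 too remote to interfere.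

Step 3
Reactants: 3 (3S,6R)-6,7-epoxy-3,7-dimethyl-3-(trimethylsilyloxy)oct-1-ene
Product: 4 (3R,6S)-2,6-dimethyl-6-(trimethylsilyloxy)octa-1,7-dien-3-ol
Conditions: Et2Al(tmp) [from lithium 2,2,6,6-tetramethylpiperidide (n-BuLi, 2,2,6,6-tetramethylpiperidine) and Et2AlCl], toluene, 0 °C; aq. potassium sodium tartrate
Reagents that add atoms: none
Why: Aluminium amide isomerization of an epoxide to an allylic alcohol by syn β-elimination, in which a hydrogen of the C8 methyl cis to H-7 is removed as the C8–O bond breaks, so the C7–O bond and its R configuration are kept.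

Step 4
Reactants: 4 (3R,6S)-2,6-dimethyl-6-(trimethylsilyloxy)octa-1,7-dien-3-ol
Product: 5 (3R,6S)-3-(tert-butyldimethylsilyloxy)-2,6-dimethyl-6-(trimethylsilyloxy)octa-1,7-diene
Conditions: TBSOTf, 2,6-lutidine, CH2Cl2, −78 °C
Reagents that add atoms: tert-butyldimethylsilyl triflate, CC(C)(C)[Si](C)(C)OS(=O)(=O)C(F)(F)F
Why: Silylation of the secondary allylic C7 hydroxyl with a group that should last to the final step and that later blocks any C7-directed epoxidation of the C8 methylene.

Step 5
Reactants: 5 (3R,6S)-3-(tert-butyldimethylsilyloxy)-2,6-dimethyl-6-(trimethylsilyloxy)octa-1,7-diene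
Product: 7 (3S,6R)-6-(tert-butyldimethylsilyloxy)-7-(chloromethyl)-3-methylocta-1,7-dien-3-ol, via chloride silyl ether 6 (not isolated)
Conditions: NCS, PhSeCl (10 mol%), CH2Cl2, rt; then MeOH, PPTS, rt
Reagents that add atoms: N-chlorosuccinimide, O=C1CCC(=O)N1Cl
Why: Selenium-catalysed ene-type allylic chlorination (PhSeCl addition, loss of HCl to the allyl selenide, chloride delivery with allylic shift) should turn the isopropenyl group into the 2-(chloromethyl)allyl unit, the vinyl group having no allylic hydrogen, and mild acid methanolysis then frees the tertiary C4 hydroxyl without touching the C7 silyl ether.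

Step 6
Reactants: 8 5-hexyn-1-ol
Product: 9 tert-butyl(hex-5-yn-1-yloxy)dimethylsilane
Conditions: TBSCl, imidazole, CH2Cl2, rt
Reagents that add atoms: tert-butyldimethylsilyl chloride, CC(C)(C)[Si](C)(C)Cl
Why: Silylation of the primary alcohol, which is the future C15, so that the carboalumination sees only the alkyne.

Step 7
Reactants: 9 tert-butyl(hex-5-yn-1-yloxy)dimethylsilane
Product: 11 (E)-7-(tert-butyldimethylsilyloxy)-3-methylhept-2-en-1-ol, via alkenylalane 10 (not isolated)
Conditions: AlMe3 (2 equiv), Cp2ZrCl2 (0.25 equiv), CH2Cl2, 0 °C → rt; then n-BuLi, THF, −78 °C; (CH2O)n, rt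
Reagents that add atoms: trimethylaluminium, C[Al](C)C; formaldehyde (as paraformaldehyde), C=O
Why: Negishi zirconium-catalysed carboalumination adds methyl and aluminium syn across the terminal alkyne (methyl to C12), and hydroxymethylation of the alanate with retention should give the (E)-C11=C12 alkene with C10 as the allylic carbinol.

Step 8
Reactants: 11 (E)-7-(tert-butyldimethylsilyloxy)-3-methylhept-2-en-1-ol
Product: 13 (E)-tert-butyldimethyl[5-methyl-7-(phenylsulfonyl)hept-5-enyloxy]silane, via allylic bromide 12 (not isolated)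
Conditions: CBr4, PPh3, CH2Cl2, 0 °C; then PhSO2Na, Bu4NI (cat.), DMF, rt
Reagents that add atoms: sodium benzenesulfinate, [Na+].[O-]S(=O)c1ccccc1
Why: Appel bromination followed by S-alkylation of the sulfinate at the primary allylic carbon (direct displacement) should give the C10 sulfone without moving or isomerizing the alkene.

Step 9
Reactants: 13 (E)-tert-butyldimethyl[5-methyl-7-(phenylsulfonyl)hept-5-enyloxy]silane
Product: 14 (E)-5-methyl-7-(phenylsulfonyl)hept-5-en-1-ol
Conditions: CSA (cat.), MeOH, rt
Reagents that add atoms: none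
Why: Acid-catalysed methanolysis of a primary silyl ether, chosen over basic fluoride so that the allyl sulfone is not isomerized to the vinyl sulfone.

Step 10
Reactants: 14 (E)-5-methyl-7-(phenylsulfonyl)hept-5-en-1-ol
Product: 15 (E)-5-methyl-7-(phenylsulfonyl)hept-5-enoic acid
Conditions: TEMPO (cat.), PhI(OAc)2 (2.2 equiv), MeCN–H2O, rt
Reagents that add atoms: water, O
Why: Oxoammonium-catalysed oxidation of the primary alcohol through the aldehyde hydrate to the acid, conditions that leave the alkene and the sulfone alone.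

Step 11
Reactants: 15 (E)-5-methyl-7-(phenylsulfonyl)hept-5-enoic acid; 7 (3S,6R)-6-(tert-butyldimethylsilyloxy)-7-(chloromethyl)-3-methylocta-1,7-dien-3-ol
Product: 17 (3S,6R)-6-(tert-butyldimethylsilyloxy)-7-(chloromethyl)-3-methylocta-1,7-dien-3-yl (E)-5-methyl-7-(phenylsulfonyl)hept-5-enoate, via acid chloride 16 (not isolated)
Conditions: 15, (COCl)2, DMF (cat.), CH2Cl2, 0 °C → rt, evaporate; 7, n-BuLi, THF, −78 °C; then 16, −78 → −20 °C
Reagents that add atoms: none
Why: Acylation of the lithium alkoxide of a hindered tertiary allylic alcohol by an acid chloride, the usual way to esterify acid-sensitive tertiary carbinols, and at −78 °C O-acylation should outrun both displacement of the allylic chloride and deprotonation of the sulfone.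

Step 12
Reactants: 17 open-chain C4 ester
Product: 18 C10-phenylsulfonyl 14-membered lactone (4S,7R)
Conditions: KN(SiMe3)2 (1.05 equiv), 18-crown-6, THF, slow addition (final 2 mM), −78 → 0 °C
Reagents that add atoms: none
Why: Intramolecular alkylation of the sulfone-stabilised allyl carbanion (the allylic sulfone CH2 is far more acidic than the ester α-CH2) by the 2-substituted allylic chloride under high dilution closes the 14-membered ring at C9–C10, direct and allylic displacement giving the same bond.

Step 13
Reactants: 18 C10-phenylsulfonyl 14-membered lactone (4S,7R)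
Product: 19 14-membered lactone (4S,7R)
Conditions: Na(Hg) (6%), Na2HPO4, MeOH–THF, −20 °C
Reagents that add atoms: none
Why: Reductive desulfonylation with sodium amalgam, buffered and cold so that protonation at C10 keeps the (E)-C11=C12 alkene in place and the hindered tertiary allylic lactone is not touched.

Step 14
Reactants: 19 14-membered lactone (4S,7R)
Product: 22 14-membered carbocyclic C15 acid (1R,7R), via silyl ketene acetal 20 (not isolated), via trimethylsilyl ester 21 (not isolated)
Conditions: LiN(iPr)2 (1.3 equiv), TMSCl–Et3N (present from the start), THF, −78 °C → rt, then 50 °C; 1 M HCl work-up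
Reagents that add atoms: none
Why: Ireland–Claisen rearrangement used as a macrolactone-to-carbocycle ring transposition, a reaction type established for vinyl-substituted lactones and macrolides. Kinetic deprotonation in THF with in-situ silylation should give ketene acetal 20 with C14 cis to the ring oxygen, and the [3,3] shift then runs through the six-membered chair array C1–C15–O–C4–C3–C2, forming C1–C2 as C4–O breaks on the same face. The 14-membered carbocycle is closed by this sigmatropic shift itself (C15 and O leave the ring, C2 and C3 enter it), so the ring size is conserved and no separate cyclization mode is involved. C1 is set by the (4S) carbinol carbon: in the chair with C14 pseudoaxial on C1 and C5 equatorial on C4 the new bond forms on the face that gives (1R), and the equatorial C5 ends trans to C2 in the new (E)-C3=C4 alkene. The step needs E geometry and clean C4-to-C1 transfer, and both should be secured by the ketene acetal geometry together with the C5–C14 tether, which can bridge a pseudoaxial C14 to an equatorial C5 but not to an axial C5 on the opposite face. Acidic work-up hydrolyses silyl ester 21 to acid 22.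

Step 15
Reactants: 22 14-membered carbocyclic C15 acid (1R,7R)
Product: 23 methyl ester of 22
Conditions: MeI, K2CO3, DMF, rt
Reagents that add atoms: iodomethane, CI
Why: O-alkylation of the carboxylate, mild enough not to epimerize C1.

Step 16
Reactants: 23 methyl ester of 22
Product: 24 C15 tertiary alcohol (1R,7R)
Conditions: MeMgBr (4 equiv), THF, −20 → 0 °C; aq. NH4Cl
Reagents that add atoms: methylmagnesium bromide, C[Mg]Br
Why: Double Grignard addition to the ester gives the C15 dimethyl carbinol, addition being faster than enolization at low temperature so that C1 is kept.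

Step 17
Reactants: 24 C15 tertiary alcohol (1R,7R)
Product: 25 (3R,4R)-epoxy alcohol
Conditions: VO(acac)2 (5 mol%), t-BuOOH (1.5 equiv), 2,6-lutidine (0.2 equiv), CH2Cl2, 0 °C
Reagents that add atoms: tert-butyl hydroperoxide, CC(C)(C)OO
Why: Hydroxyl-directed epoxidation in which the vanadate ester of the C15 carbinol reaches only the bishomoallylic (E)-C3=C4 alkene (C7–O is silylated and C11=C12 lies one atom further), and with a C2 hydrogen eclipsing the C4 methyl (allylic 1,3-strain) and C14 anti to C3 the oxygen should be delivered to the face that gives the (3R,4R)-epoxide, the amine buffer holding back premature ring opening.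

Step 18
Reactants: 25 (3R,4R)-epoxy alcohol
Product: 27 bicyclic ether C3 alcohol (1R,3R,4S,7R), via triethylsilyl ether 26 (not isolated)
Conditions: Et3SiOTf (2.2 equiv), 2,6-lutidine, MeNO2, −25 → 0 °C; then MeOH, PPTS, rt
Reagents that add atoms: none
Why: Silyl-triflate-promoted endo-selective opening of a trisubstituted epoxy alcohol (6-endo-tet), in which the silylated epoxide lengthens its bond to the tertiary C4 and the C15 oxygen attacks C4 with inversion to set (4S) while C3 keeps its oxygen (3R), after which methanolysis frees the C3 hydroxyl and leaves the C7 silyl ether.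

Step 19
Reactants: 27 bicyclic ether C3 alcohol (1R,3R,4S,7R)
Product: 28 C3 acetate C7 silyl ether
Conditions: Ac2O, DMAP, pyridine, CH2Cl2, rt
Reagents that add atoms: acetic anhydride, CC(=O)OC(C)=O
Why: DMAP-catalysed acetylation of the hindered secondary C3 hydroxyl, the only free hydroxyl in the molecule.

Step 20
Reactants: 28 C3 acetate C7 silyl ether
Product: 29 target (1R,3R,4S,7R)
Conditions: HF·pyridine, pyridine, THF, 0 °C → rt
Reagents that add atoms: none
Why: Buffered fluoride cleavage of the C7 silyl ether, under which the C3 acetate, the allylic alcohol and the tertiary ether bonds should survive.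

**Compound list**

1 | (S)-(+)-linalool, (3S)-3,7-dimethylocta-1,6-dien-3-ol | CC(C)=CCC[C@](C)(O)C=C | starting material
2 | (3S)-3,7-dimethyl-3-(trimethylsilyloxy)octa-1,6-diene | CC(C)=CCC[C@](C)(O[Si](C)(C)C)C=C | intermediate
3 | (3S,6R)-6,7-epoxy-3,7-dimethyl-3-(trimethylsilyloxy)oct-1-ene | CC1(C)O[C@@H]1CC[C@](C)(O[Si](C)(C)C)C=C | intermediate
4 | (3R,6S)-2,6-dimethyl-6-(trimethylsilyloxy)octa-1,7-dien-3-ol | C=C(C)[C@H](O)CC[C@](C)(O[Si](C)(C)C)C=C | intermediate
5 | (3R,6S)-3-(tert-butyldimethylsilyloxy)-2,6-dimethyl-6-(trimethylsilyloxy)octa-1,7-diene | C=C(C)[C@H](O[Si](C)(C)C(C)(C)C)CC[C@](C)(O[Si](C)(C)C)C=C | intermediate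
6 | (3R,6S)-3-(tert-butyldimethylsilyloxy)-2-(chloromethyl)-6-methyl-6-(trimethylsilyloxy)octa-1,7-diene (not isolated) | C=C(CCl)[C@H](O[Si](C)(C)C(C)(C)C)CC[C@](C)(O[Si](C)(C)C)C=C | intermediate
7 | (3S,6R)-6-(tert-butyldimethylsilyloxy)-7-(chloromethyl)-3-methylocta-1,7-dien-3-ol | C=C(CCl)[C@H](O[Si](C)(C)C(C)(C)C)CC[C@](C)(O)C=C | intermediate
8 | 5-hexyn-1-ol | C#CCCCCO | starting material
9 | tert-butyl(hex-5-yn-1-yloxy)dimethylsilane | C#CCCCCO[Si](C)(C)C(C)(C)C | intermediate
10 | (E)-[6-(tert-butyldimethylsilyloxy)-2-methylhex-1-enyl]dimethylalane (not isolated) | C[Al](C)/C=C(\C)CCCCO[Si](C)(C)C(C)(C)C | intermediate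
11 | (E)-7-(tert-butyldimethylsilyloxy)-3-methylhept-2-en-1-ol | OC/C=C(\C)CCCCO[Si](C)(C)C(C)(C)C | intermediate
12 | (E)-1-bromo-7-(tert-butyldimethylsilyloxy)-3-methylhept-2-ene (not isolated) | BrC/C=C(\C)CCCCO[Si](C)(C)C(C)(C)C | intermediate
13 | (E)-tert-butyldimethyl[5-methyl-7-(phenylsulfonyl)hept-5-enyloxy]silane | O=S(=O)(C/C=C(\C)CCCCO[Si](C)(C)C(C)(C)C)c1ccccc1 | intermediate
14 | (E)-5-methyl-7-(phenylsulfonyl)hept-5-en-1-ol | O=S(=O)(C/C=C(\C)CCCCO)c1ccccc1 | intermediate
15 | (E)-5-methyl-7-(phenylsulfonyl)hept-5-enoic acid | O=C(O)CCC/C(C)=C/CS(=O)(=O)c1ccccc1 | intermediate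
16 | (E)-5-methyl-7-(phenylsulfonyl)hept-5-enoyl chloride (not isolated) | O=C(Cl)CCC/C(C)=C/CS(=O)(=O)c1ccccc1 | intermediate
17 | (3S,6R)-6-(tert-butyldimethylsilyloxy)-7-(chloromethyl)-3-methylocta-1,7-dien-3-yl (E)-5-methyl-7-(phenylsulfonyl)hept-5-enoate | C=C(CCl)[C@H](O[Si](C)(C)C(C)(C)C)CC[C@](C)(OC(=O)CCC/C(C)=C/CS(=O)(=O)c1ccccc1)C=C | intermediate
18 | 14-membered lactone (4S,7R) with the C15 ester on the C4 oxygen: C4 methyl and vinyl, C7 OTBS, C8 methylene, C10 phenylsulfonyl (epimers), (E)-C11=C12 with C12 methyl | C=C1CC(S(=O)(=O)c2ccccc2)/C=C(\C)CCCC(=O)O[C@](C)(C=C)CC[C@H]1O[Si](C)(C)C(C)(C)C | intermediate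
19 | 14-membered lactone (4S,7R), key-step precursor: as 18 with C10 as CH2 | C=C1CC/C=C(\C)CCCC(=O)O[C@](C)(C=C)CC[C@H]1O[Si](C)(C)C(C)(C)C | intermediate
20 | trimethylsilyl ketene acetal of 19, C14 cis to the ring oxygen (not isolated) | C=C1CC/C=C(\C)CC/C=C(/O[Si](C)(C)C)O[C@](C)(C=C)CC[C@H]1O[Si](C)(C)C(C)(C)C | intermediate
21 | trimethylsilyl ester of acid 22 (not isolated) | C=C1CC/C=C(\C)CC[C@@H](C(=O)O[Si](C)(C)C)C/C=C(\C)CC[C@H]1O[Si](C)(C)C(C)(C)C | intermediate
22 | 14-membered carbocyclic acid (1R,7R), key-step product: C15 acid on C1, (E)-C3=C4 with C4 methyl, C7 OTBS, C8 methylene, (E)-C11=C12 with C12 methyl | C=C1CC/C=C(\C)CC[C@@H](C(=O)O)C/C=C(\C)CC[C@H]1O[Si](C)(C)C(C)(C)C | intermediate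
23 | methyl ester of 22 | C=C1CC/C=C(\C)CC[C@@H](C(=O)OC)C/C=C(\C)CC[C@H]1O[Si](C)(C)C(C)(C)C | intermediate
24 | C15 tertiary alcohol (1R,7R): C1 carries C(CH3)2OH | C=C1CC/C=C(\C)CC[C@@H](C(C)(C)O)C/C=C(\C)CC[C@H]1O[Si](C)(C)C(C)(C)C | intermediate
25 | (1R,3R,4R,7R)-3,4-epoxide of 24 | C=C1CC/C=C(\C)CC[C@@H](C(C)(C)O)C[C@H]2O[C@]2(C)CC[C@H]1O[Si](C)(C)C(C)(C)C | intermediate
26 | bicyclic ether (1R,3R,4S,7R) with C3 OSiEt3 and C7 OTBS (not isolated) | C=C1CC/C=C(\C)CC[C@@H]2C[C@@H](O[Si](CC)(CC)CC)[C@](C)(CC[C@H]1O[Si](C)(C)C(C)(C)C)OC2(C)C | intermediate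
27 | bicyclic ether (1R,3R,4S,7R) with C3 OH and C7 OTBS | C=C1CC/C=C(\C)CC[C@@H]2C[C@@H](O)[C@](C)(CC[C@H]1O[Si](C)(C)C(C)(C)C)OC2(C)C | intermediate
28 | bicyclic ether (1R,3R,4S,7R) with C3 OAc and C7 OTBS | C=C1CC/C=C(\C)CC[C@@H]2C[C@@H](OC(C)=O)[C@](C)(CC[C@H]1O[Si](C)(C)C(C)(C)C)OC2(C)C | intermediate
29 | CNP0202897.1, (1R,3R,4S,7R) in the locants used here | C=C1CC/C=C(\C)CC[C@@H]2C[C@@H](OC(C)=O)[C@](C)(CC[C@H]1O)OC2(C)C | target

**Step count and risks**

Total step count: 20.
Longest linear sequence: 15 steps (from 1 through steps 1–5 and 11–20; the branch from 8 through steps 6–10 and 11–20 is equally long).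

Steps most likely to fail:

Step 14 (key step). The C4-to-C1 relay may erode through a mixed ketene acetal geometry or a boat transition state, giving C1 epimers; the tertiary allylic C–O bond may also ionise on warming. The fallback sets out from 19 and comes back at 22. It moves stereocontrol from the substrate to a reagent and changes the rearranging species from a silyl to a boron ketene acetal. Soft enolization of 19 with (S,S)-2-bromo-4,5-diphenyl-1,3-bis[3,5-bis(trifluoromethyl)phenylsulfonyl]-1,3,2-diazaborolidine and Et3N (toluene–hexane, −78 °C) would give the boron ketene acetal F1. Its geometry is fixed by the amine and solvent pair and its rearrangement face by the boron ligand; (S,S) is shown, and the controller enantiomer that reinforces C4 would be used. The [3,3] shift at −20 to 4 °C and aqueous work-up would return acid 22. Boron-enolate Claisen contraction of macrolactones under such reagent control is known chemistry.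

Step 18. The opening may leak into the 5-exo channel (attack at C3, giving a tetrahydrofuran), or the developing C4 cation may undergo hydride shift or elimination. The fallback sets out from 24, bypasses the epoxide (steps 17 and 18) and comes back at 27. Hg(O2CCF3)2 in MeNO2 at −20 °C should effect reversible Markovnikov alkoxymercuration (C15 oxygen to the tertiary C4, mercury anti at C3), giving the organomercurial F2. Oxidative demercuration (O2, NaBH4, DMF) would give the C3 alcohols F3 as an epimer mixture, and Dess–Martin periodinane the C3 ketone F4. Hydride reduction (NaBH4 or LiBH(sBu)3, chosen for the C3 epimer needed) would return to 27. C4 is then set by the ring closure under thermodynamic control and C3 by the reduction.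

Step 5. The selenium-catalysed chlorination may lose chemoselectivity (attack at the vinyl group, or abstraction toward C7 instead of the methyl), or the tertiary silyl ether may be lost early and the freed hydroxyl join in. The fallback sets out from 5 and comes back at 6, which is methanolysed to 7 as in step 5. Allylic hydroxylation of the isopropenyl methyl with SeO2 (cat.) and t-BuOOH in CH2Cl2 would give the allylic alcohol F5, and PPh3/CCl4 would convert it into chloride 6.

Further compounds
F1 | step 14 | boron ketene acetal of 19 with the (S,S)-4,5-diphenyl-1,3-bis[3,5-bis(trifluoromethyl)phenylsulfonyl]-1,3,2-diazaborolidin-2-yl group on oxygen, C14 cis to the ring oxygen | C=C1CC/C=C(\C)CC/C=C(/OB2N(S(=O)(=O)c3cc(C(F)(F)F)cc(C(F)(F)F)c3)[C@@H](c3ccccc3)[C@H](c3ccccc3)N2S(=O)(=O)c2cc(C(F)(F)F)cc(C(F)(F)F)c2)O[C@](C)(C=C)CC[C@H]1O[Si](C)(C)C(C)(C)C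
F2 | step 18 | bicyclic ether (1R,4S,7R) with C3 trifluoroacetoxymercurio group anti to the C4–O bond and C7 OTBS | C=C1CC/C=C(\C)CC[C@@H]2C[C@@H]([Hg]OC(=O)C(F)(F)F)[C@](C)(CC[C@H]1O[Si](C)(C)C(C)(C)C)OC2(C)C
F3 | step 18 | bicyclic ether (1R,4S,7R) C3 alcohols, mixture of C3 epimers, C7 OTBS | C=C1CC/C=C(\C)CC[C@@H]2CC(O)[C@](C)(CC[C@H]1O[Si](C)(C)C(C)(C)C)OC2(C)C
F4 | step 18 | bicyclic ether (1R,4S,7R) C3 ketone, C7 OTBS | C=C1CC/C=C(\C)CC[C@@H]2CC(=O)[C@](C)(CC[C@H]1O[Si](C)(C)C(C)(C)C)OC2(C)C
F5 | step 5 | (3R,6S)-3-(tert-butyldimethylsilyloxy)-2-(hydroxymethyl)-6-methyl-6-(trimethylsilyloxy)octa-1,7-diene | C=C(CO)[C@H](O[Si](C)(C)C(C)(C)C)CC[C@](C)(O[Si](C)(C)C)C=C
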